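**Assumptions (one line each)**
- The Josiphos enantiomer written in Step 1 is taken to give the enantiomer of 2 shown; if the sense is opposite, the mirror-image ligand (also commercial) is used.
- The target is drawn as the free base; it would be isolated as its bis-hydrochloride and neutralised.

## Retrosynthetic overview
1. The target comes from hydrazinolysis of bis(imidazo[1,2-a]pyrimidine) 17; the two different amides come from the homotopic CH2OH arms of C2-symmetric diol 5, differentiated once by monosilylation.
2. The imidazo[1,2-a]pyrimidines (masked 2-aminoimidazoles) come from an all-trans bis(bromoacetyl)cyclobutane and 2-aminopyrimidine.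
3. The all-trans diacetyl diester 3 comes from thermodynamic epimerisation of the cis,trans,cis diketo diacid 2.
4. Key new disconnection: both acetyl C–CH3 bonds and the absolute configuration come from a Pd-catalysed double enantioselective desymmetrising methylation of the meso dianhydride 1.
5. Ring order: the cyclobutane is bought (in 1); two imidazo[1,2-a]pyrimidines are formed (Step 9) and opened to the 2-aminoimidazoles (Step 14); both pyrroles are bought.

## Route

**Step 1**
Reactants: 1, cis,trans,cis-cyclobutane-1,2,3,4-tetracarboxylic dianhydride (meso maleic anhydride photodimer)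
Product: 2, (1S,2S,3S,4S)-3,4-diacetylcyclobutane-1,2-dicarboxylic acid (each acetyl cis to its neighbouring CO2H; the two CO2H trans; the two acetyls trans; C2-symmetric)
Conditions: Me2Zn (3 equiv), Pd(OAc)2 (10 mol %), (R)-(Sp)-Josiphos (12 mol %), 4-fluorostyrene (0.5 equiv), THF/NMP 4:1, 0 → 40 °C; 1 M HCl work-up
Reagents that add atoms: dimethylzinc, C[Zn]C
Why: Proposed new method: Pd(0)/Josiphos inserts into one of the two enantiotopic acyl C–O bonds of each anhydride ring (enantio-determining), then Zn-to-Pd methyl transfer and acyl–CH3 reductive elimination give a γ-keto carboxylate; because the two rings of 1 are related by a C2 axis, the same catalyst preference at both gives the C2-symmetric product with adjacent acetyls and adjacent trans acids, while a mismatch gives a separable centrosymmetric 1,3-diacetyl isomer, so the ee of 2 is amplified; the ring stereocentres are inherited from 1 and the catalyst decides which carbons keep CO2H, i.e. the absolute configuration; closest known reaction type is the Pd- or Rh-catalysed enantioselective alkylation of simple meso succinic mono-anhydrides with diorganozincs.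

**Step 2**
Reactants: 2
Product: 3, dimethyl (1S,2S,3R,4R)-3,4-diacetylcyclobutane-1,2-dicarboxylate (all-trans)
Conditions: MeI, K2CO3, DMF, 0 °C → rt; work-up; then DBU (0.3 equiv), CH2Cl2, rt → 40 °C; recrystallise
Reagents that add atoms: iodomethane, CI
Why: Carboxylate O-alkylation, then base-mediated thermodynamic epimerisation (enolisation) of the two acetyl-bearing carbons moves each acetyl trans to both neighbours, while the less acidic ester-bearing carbons that carry the absolute configuration are untouched.

**Step 3**
Reactants: 3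
Product: 4, dimethyl (1S,2S,3R,4R)-3,4-bis(2-methyl-1,3-dioxolan-2-yl)cyclobutane-1,2-dicarboxylate
Conditions: ethylene glycol, TsOH (cat.), benzene, reflux (Dean–Stark)
Reagents that add atoms: ethylene glycol, OCCO
Why: Standard acid-catalysed ketalisation protects both methyl ketones; the all-trans isomer is already the thermodynamic one, so no stereochemical change.

**Step 4**
Reactants: 4
Product: 5, [(1R,2R,3S,4S)-3,4-bis(2-methyl-1,3-dioxolan-2-yl)cyclobutane-1,2-diyl]dimethanol (all-trans, C2-symmetric)
Conditions: LiAlH4, THF, 0 °C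
Reagents that add atoms: none
Why: Hydride reduction of esters to primary alcohols with ketals inert; this makes the arm-bearing stereocentres non-epimerisable.

**Step 5**
Reactants: 5
Product: 6, mono-triisopropylsilyl ether of 5 (all-trans; one CH2OH, one CH2OTIPS)
Conditions: NaH (1.0 equiv), THF, 0 °C → rt; then TIPSCl (1.0 equiv)
Reagents that add atoms: triisopropylsilyl chloride, CC(C)[Si](Cl)(C(C)C)C(C)C
Why: Monosilylation of a symmetric diol via its mono-sodium alkoxide; the two OH groups are homotopic (C2 axis), so only one mono-ether can form.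

**Step 6**
Reactants: 6
Product: 7, all-trans 1-(azidomethyl)-2-(triisopropylsilyloxymethyl)-3,4-bis(2-methyl-1,3-dioxolan-2-yl)cyclobutane
Conditions: MsCl, Et3N, CH2Cl2, 0 °C; then NaN3, DMF, 70 °C
Reagents that add atoms: sodium azide, [Na+].[N-]=[N+]=[N-]
Why: Mesylation followed by SN2 azide displacement at a primary carbon; no stereocentre is involved.

**Step 7**
Reactants: 7
Product: 8, all-trans 1,2-diacetyl-3-(triisopropylsilyloxymethyl)-4-(azidomethyl)cyclobutane
Conditions: PPTS, acetone/H2O, 55 °C
Reagents that add atoms: water, O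
Why: Mild acid-catalysed ketal hydrolysis that leaves the primary TIPS ether and the azide intact; the all-trans diketone is the thermodynamic isomer.

**Step 8**
Reactants: 8
Product: 9, all-trans 1,2-bis(bromoacetyl)-3-(triisopropylsilyloxymethyl)-4-(azidomethyl)cyclobutane
Conditions: LiHMDS (2.4 equiv), THF, −78 °C, then TMSCl; NBS (2.1 equiv), THF, 0 °C
Reagents that add atoms: N-bromosuccinimide, O=C1CCC(=O)N1Br
Why: Kinetic enolisation occurs at the unhindered CH3 (a ring-side enolate would add strain), and bromination of the terminal silyl enol ethers gives the bromomethyl ketones; the trans diacetyl geometry prevents intramolecular aldol.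

**Step 9**
Reactants: 9; 10, 2-aminopyrimidine
Product: 11, all-trans 1,2-bis(imidazo[1,2-a]pyrimidin-2-yl)-3-(triisopropylsilyloxymethyl)-4-(azidomethyl)cyclobutane
Conditions: 10 (6 equiv), NaHCO3, EtOH, 80 °C
Reagents that add atoms: 2-aminopyrimidine (10), Nc1ncccn1
Why: Tschitschibabin-type imidazo[1,2-a]pyrimidine annulation (ring-N alkylation, then cyclodehydration onto the ketone) installs both masked 2-aminoimidazoles and removes the last epimerisable centres.

**Step 10**
Reactants: 11; 12, 2-(trichloroacetyl)pyrrole
Product: 13, the pyrrole-2-carboxamide of the amine from 11 (TIPS ether retained)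
Conditions: PPh3, THF/H2O, 45 °C; then 12, Et3N, MeCN, rt
Reagents that add atoms: 2-(trichloroacetyl)pyrrole (12), O=C(c1ccc[nH]1)C(Cl)(Cl)Cl
Why: Staudinger reduction of the azide, then haloform-type acyl transfer from the trichloromethyl ketone to the primary amine (CHCl3 leaves).

**Step 11**
Reactants: 13
Product: 14, the primary alcohol from desilylation of 13
Conditions: TBAF, AcOH (buffer), THF, rt
Reagents that add atoms: none
Why: Fluoride-mediated silyl ether cleavage; the amide, pyrrole and heteroarenes are inert.

**Step 12**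
Reactants: 14
Product: 15, the primary azide from 14
Conditions: PPh3, DIAD, (PhO)2P(O)N3, THF, 0 °C → rt
Reagents that add atoms: diphenylphosphoryl azide, O=P(N=[N+]=[N-])(Oc1ccccc1)Oc1ccccc1
Why: Mitsunobu azidation of a primary alcohol; HN3 is far more acidic than the pyrrole or amide N–H, so azide is the nucleophile.

**Step 13**
Reactants: 15; 16, 4-bromo-2-(trichloroacetyl)pyrrole
Product: 17, all-trans 1,2-bis(imidazo[1,2-a]pyrimidin-2-yl)cyclobutane carrying CH2NHCO(pyrrol-2-yl) and CH2NHCO(4-bromopyrrol-2-yl) arms
Conditions: PPh3, THF/H2O, 45 °C; then 16, Na2CO3, DMF, rt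
Reagents that add atoms: 4-bromo-2-(trichloroacetyl)pyrrole (16), O=C(c1cc(Br)c[nH]1)C(Cl)(Cl)Cl
Why: Staudinger reduction then haloform-type N-acylation, as in Step 10.

**Step 14**
Reactants: 17
Product: 18, desbromosceptrin (target)
Conditions: N2H4·H2O, EtOH, 90 °C (sealed); HCl/MeOH for isolation, then neutralise
Reagents that add atoms: none
Why: Hydrazine adds to the electron-poor pyrimidine ring and excises C5–C7 as pyrazole, leaving the former N8 as the exocyclic NH2 of each 2-aminoimidazole; the amides, C–Br bond and stereocentres are untouched.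

## Compound list
1 | cis,trans,cis-cyclobutane-1,2,3,4-tetracarboxylic dianhydride | O=C2[C@@H]1[C@H](C(=O)O2)[C@@H](C(=O)O3)[C@H]1C3=O | starting material
2 | (1S,2S,3S,4S)-3,4-diacetylcyclobutane-1,2-dicarboxylic acid | CC(=O)[C@@H]1[C@H](C(=O)O)[C@@H](C(=O)O)[C@H]1C(C)=O | intermediate
3 | dimethyl (1S,2S,3R,4R)-3,4-diacetylcyclobutane-1,2-dicarboxylate | CC(=O)[C@H]1[C@H](C(=O)OC)[C@@H](C(=O)OC)[C@@H]1C(C)=O | intermediate
4 | dimethyl (1S,2S,3R,4R)-3,4-bis(2-methyl-1,3-dioxolan-2-yl)cyclobutane-1,2-dicarboxylate | CC1(OCCO1)[C@H]2[C@H](C(=O)OC)[C@@H](C(=O)OC)[C@@H]2C3(C)OCCO3 | intermediate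
5 | [(1R,2R,3S,4S)-3,4-bis(2-methyl-1,3-dioxolan-2-yl)cyclobutane-1,2-diyl]dimethanol | CC1(OCCO1)[C@H]2[C@H](CO)[C@@H](CO)[C@@H]2C3(C)OCCO3 | intermediate
6 | mono-TIPS ether of 5 (all-trans) | CC1(OCCO1)[C@H]2[C@H](CO)[C@@H](CO[Si](C(C)C)(C(C)C)C(C)C)[C@@H]2C3(C)OCCO3 | intermediate
7 | azidomethyl / TIPSOCH2 bis-ketal (all-trans) | CC1(OCCO1)[C@H]2[C@H](CN=[N+]=[N-])[C@@H](CO[Si](C(C)C)(C(C)C)C(C)C)[C@@H]2C3(C)OCCO3 | intermediate
8 | all-trans 1,2-diacetyl-3-(TIPSOCH2)-4-(azidomethyl)cyclobutane | CC(=O)[C@H]1[C@H](CN=[N+]=[N-])[C@@H](CO[Si](C(C)C)(C(C)C)C(C)C)[C@@H]1C(C)=O | intermediate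
9 | all-trans 1,2-bis(bromoacetyl)-3-(TIPSOCH2)-4-(azidomethyl)cyclobutane | BrCC(=O)[C@H]1[C@H](CN=[N+]=[N-])[C@@H](CO[Si](C(C)C)(C(C)C)C(C)C)[C@@H]1C(=O)CBr | intermediate
10 | 2-aminopyrimidine | Nc1ncccn1 | starting material
11 | all-trans bis(imidazo[1,2-a]pyrimidin-2-yl) azide / TIPS ether | c1cnc2nc(cn2c1)[C@H]3[C@H](CN=[N+]=[N-])[C@@H](CO[Si](C(C)C)(C(C)C)C(C)C)[C@@H]3c4cn5cccnc5n4 | intermediate
12 | 2,2,2-trichloro-1-(1H-pyrrol-2-yl)ethan-1-one | O=C(c1ccc[nH]1)C(Cl)(Cl)Cl | starting material
13 | pyrrole-2-carboxamide / TIPS ether | c1cnc2nc(cn2c1)[C@H]3[C@H](CNC(=O)c4ccc[nH]4)[C@@H](CO[Si](C(C)C)(C(C)C)C(C)C)[C@@H]3c5cn6cccnc6n5 | intermediate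
14 | pyrrole-2-carboxamide / primary alcohol | c1cnc2nc(cn2c1)[C@H]3[C@H](CNC(=O)c4ccc[nH]4)[C@@H](CO)[C@@H]3c5cn6cccnc6n5 | intermediate
15 | pyrrole-2-carboxamide / azide | c1cnc2nc(cn2c1)[C@H]3[C@H](CNC(=O)c4ccc[nH]4)[C@@H](CN=[N+]=[N-])[C@@H]3c5cn6cccnc6n5 | intermediate
16 | 1-(4-bromo-1H-pyrrol-2-yl)-2,2,2-trichloroethan-1-one | O=C(c1cc(Br)c[nH]1)C(Cl)(Cl)Cl | starting material
17 | bis(imidazo[1,2-a]pyrimidin-2-yl) hetero-bis-amide | c1cnc2nc(cn2c1)[C@H]3[C@H](CNC(=O)c4ccc[nH]4)[C@@H](CNC(=O)c7cc(Br)c[nH]7)[C@@H]3c5cn6cccnc6n5 | intermediate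
18 | desbromosceptrin (all-trans; imidazole-bearing carbons S, CH2N-bearing carbons R) | Nc1ncc([C@H]2[C@H](CNC(=O)c3ccc[nH]3)[C@@H](CNC(=O)c3cc(Br)c[nH]3)[C@@H]2c2cnc(N)[nH]2)[nH]1 | target

## Summary
Total steps: 14. Longest linear sequence: 14 (fully linear from 1; compounds 10, 12 and 16 are purchased).

Three steps most likely to fail:
1. **Step 1 (proposed new desymmetrising double methylation).** Risks are the low solubility of 1, incomplete second ring-opening, and modest selectivity. Fallback with known chemistry: make racemic 3 by the established furan route (2,5-dimethylfuran + dimethyl acetylenedicarboxylate Diels–Alder, photoisomerisation to the 3-oxaquadricyclane, H2SO4 fragmentation to the all-trans diketo diester). The single enantiomer is then secured either by the known esterase desymmetrisation variant of that sequence (enzyme picked from a panel to deliver 3 as drawn), or by chiral SFC or lipase acylative resolution of diol 5; the route is rejoined at 3 or 5.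
2. **Step 9 (double annulation on adjacent hindered bromoketones).** Fallback: drop the masked heterocycle. Keep the ketals, complete both amide arms first, deketalise, α-chlorinate the methyl ketones (benzyltrimethylammonium dichloroiodate), displace with NaN(CHO)2, deformylate, and condense the bis(α-aminoketone) with cyanamide to form both 2-aminoimidazoles directly. The unbrominated pyrrole may be halogenated in that chlorination and might need N-protection.
3. **Step 5 (monosilylation of the C2 diol).** Fallback: convert 5 to the bis-azide, carry it through Steps 7–9, reduce to the C2-symmetric diamine, and differentiate by mono-acylation of its mono-hydrochloride with 12 (homotopic amines give one mono-amide; recycle the rest), then acylate with 16.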